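Colupulone's single carbocycle is numbered C1 (ring ketone), C2 (isobutyryl-bearing), C3 and C5 (enol carbons), C4 (monoprenyl) and C6 (gem-diprenyl). The route rests on cutting C3–C4: C3 is a carboxyl-level carbon lying between the doubly acylated C2 and C4, the α-carbon of the C5 ketone, so it is brought in as carbon disulfide. In the key step the C4 enolate of an acyclic gem-diprenyl triketone, whose C2 carries a bis(methylsulfanyl)methylene group, attacks that carbon and expels methanethiolate, closing the six-membered ring with every substituent in place. Exchange of the remaining C3 methylsulfanyl group for hydroxyl then gives the target.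

Key step: step 5

Remark: colupulone has no stereocentre (C6 bears two identical prenyl groups) and is drawn as its 3,5-dienol tautomer. The ring locants C1–C6 are also used for the corresponding carbons of the open-chain intermediates. Equivalents and temperatures are proposed values.

Step 1
Reactants: 1 pentane-2,4-dione; 2 prenyl bromide (1-bromo-3-methylbut-2-ene)
Product: 4 3,3-bis(3-methylbut-2-enyl)pentane-2,4-dione, via monoprenyl diketone 3 (not isolated)
Conditions: 2 (2.3 equiv), K2CO3 (3 equiv), dry acetone, reflux
Reagents that add atoms: none
Why: Double SN2 C-alkylation of a β-diketone potassium enolate, in which the chelated enolate in acetone and the soft allylic bromide favour carbon over oxygen in both alkylations, and the medium holds no nucleophile that could cleave the non-enolisable 1,3-diketone 4 by retro-Claisen reaction; no stereocentre arises because the two new groups are identical.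

Step 2
Reactants: 4 3,3-bis(3-methylbut-2-enyl)pentane-2,4-dione; 5 N-methoxy-N,2-dimethylpropanamide (Weinreb amide of isobutyric acid)
Product: 8 7-methyl-3,3-bis(3-methylbut-2-enyl)octane-2,4,6-trione, via lithium mono-enolate 6 (not isolated), via lithium tetrahedral adduct 7 (not isolated)
Conditions: 4 (2.0 equiv), LiN(i-Pr)2 (2.0 equiv), THF, −78 °C; 5 (1.0 equiv), −78 → 0 °C; cold 1 M HCl
Reagents that add atoms: none
Why: Crossed Claisen-type C-acylation of a ketone lithium enolate with a Weinreb amide, in which 4 has only one kind of α-proton (two equivalent acetyl groups) so that enolate 6 is regiochemically unambiguous, the amide is the limiting reagent and its chelated adduct 7 cannot acylate again so that only one acetyl group is extended, and the surplus enolate takes up the acidic proton of any 8 released early (excess 4 is recovered); 8 has no stereocentre.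

Step 3
Reactants: 8 7-methyl-3,3-bis(3-methylbut-2-enyl)octane-2,4,6-trione; 2 prenyl bromide
Product: 10 2,11-dimethyl-6,6-bis(3-methylbut-2-enyl)dodec-10-ene-3,5,7-trione, via dilithium dianion 9 (not isolated)
Conditions: LiN(i-Pr)2 (2.1 equiv), THF, −78 °C; 2 (1.0 equiv), −78 → −20 °C; cold 1 M HCl
Reagents that add atoms: none
Why: Dianion alkylation, in which the first equivalent of base removes the doubly activated proton of the β-diketone methylene, the second can then only enolise the acetyl methyl group (the other α-position of the diketonate is the tertiary isopropyl methine and the carbon between the ketones is quaternary), and the more basic, last-formed methyl-ketone enolate carbon of 9 alone undergoes SN2 alkylation by one equivalent of the allylic bromide at low temperature; no stereocentre is formed.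

Step 4
Reactants: 10 2,11-dimethyl-6,6-bis(3-methylbut-2-enyl)dodec-10-ene-3,5,7-trione; 11 carbon disulfide
Product: 13 4-[bis(methylsulfanyl)methylidene]-2,11-dimethyl-6,6-bis(3-methylbut-2-enyl)dodec-10-ene-3,5,7-trione, via dipotassium ene-dithiolate 12 (not isolated)
Conditions: K2CO3 (3 equiv), 11 (1.5 equiv), DMF, 0 °C → rt; then MeI (2.5 equiv), 0 °C → rt
Reagents that add atoms: iodomethane, CI
Why: Standard α-oxo ketene dithioacetal synthesis, in which carbonate deprotonates only the β-diketone methylene (ring position C2), the enolate adds to CS2, a second deprotonation gives the ene-1,1-dithiolate 12 and double SN2 S-methylation gives 13, while the ketone α-methylene at C4 is not acidic enough to be touched; no stereocentre is formed and the new alkene carries two identical sulfur groups.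

Step 5
Reactants: 13 4-[bis(methylsulfanyl)methylidene]-2,11-dimethyl-6,6-bis(3-methylbut-2-enyl)dodec-10-ene-3,5,7-trione
Product: 15 5-hydroxy-3-(methylsulfanyl)-2-(2-methylpropanoyl)-4,6,6-tris(3-methylbut-2-enyl)cyclohexa-2,4-dien-1-one, via lithium C4 enolate 14 (not isolated)
Conditions: LiN(SiMe3)2 (2.2 equiv), THF, −78 °C → rt, argon; cold 1 M HCl to pH 3
Reagents that add atoms: none
Why: LiN(SiMe3)2 removes a proton from C4, the α-methylene of the C5 ketone (the only other α-proton, the isobutyryl methine, is tertiary, less acidic and its enolate cannot reach an electrophile), and the enolate carbon of 14 adds to C3, the ketene dithioacetal carbon activated by both the C1 and the isobutyryl carbonyl groups; collapse of the stabilised C2 carbanion expels methanethiolate and the acidic C4–H of the first-formed ring is then removed, which is why two equivalents of base are used. The closest known reaction type is the intermolecular conjugate addition–elimination (nucleophilic vinylic substitution) of ketone enolates on α-oxo ketene dithioacetals, applied here within one molecule. The single ring closes in a 6-endo-trig mode (the C2=C3 bond lies inside the new ring), made accessible by the easy twisting of the push–pull C2=C3 bond and by the Thorpe–Ingold compression of the gem-diprenyl C6 that links the two reacting ends. No stereocentre is formed, and because C3 carries two identical methylsulfanyl groups the alkene geometry of 13 is irrelevant. The step needs C- over O-attack of the enolate on C3 and attack at C3 in preference to aldol addition to the isobutyryl carbonyl; the tight lithium–oxygen pair in THF and the soft acceptor favour carbon, and only the C–C pathway is made irreversible by thiolate loss and formation of the delocalised enolate of 15, so reversible aldol adducts should drain into it.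

Step 6
Reactants: 15 5-hydroxy-3-(methylsulfanyl)-2-(2-methylpropanoyl)-4,6,6-tris(3-methylbut-2-enyl)cyclohexa-2,4-dien-1-one
Product: 16 colupulone, 3,5-dihydroxy-2-(2-methylpropanoyl)-4,6,6-tris(3-methylbut-2-enyl)cyclohexa-2,4-dien-1-one
Conditions: 2 M aq. NaOH, 1,4-dioxane (degassed), 80 °C, argon; cold 1 M HCl
Reagents that add atoms: sodium hydroxide, [Na+].[OH-]
Why: Nucleophilic vinylic substitution (addition–elimination) on a vinylogous thioester, in which C3 is β to both the C1 ketone and the isobutyryl carbonyl so that hydroxide adds there and methanethiolate leaves, the product being held as the delocalised β-triketone enolate whose charge also shields the C1 and C5 carbonyl groups from retro-Claisen cleavage until acidification under argon releases colupulone; the target has no stereocentre.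

Compound list
1 | pentane-2,4-dione (acetylacetone) | CC(=O)CC(C)=O | starting material
2 | prenyl bromide (1-bromo-3-methylbut-2-ene) | CC(C)=CCBr | starting material
3 | 3-(3-methylbut-2-enyl)pentane-2,4-dione | CC(=O)C(CC=C(C)C)C(C)=O | intermediate
4 | 3,3-bis(3-methylbut-2-enyl)pentane-2,4-dione | CC(=O)C(CC=C(C)C)(CC=C(C)C)C(C)=O | intermediate
5 | N-methoxy-N,2-dimethylpropanamide | CON(C)C(=O)C(C)C | starting material
6 | lithium 3-acetyl-6-methyl-3-(3-methylbut-2-enyl)hepta-1,5-dien-2-olate (mono-enolate of 4 at one acetyl methyl group) | [Li+].[O-]C(=C)C(CC=C(C)C)(CC=C(C)C)C(C)=O | intermediate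
7 | lithium alkoxide adduct of 6 and 5: 8 in which the isobutyryl carbonyl carbon bears O–Li and N(OMe)Me (racemic) | [Li+].CC(=O)C(CC=C(C)C)(CC=C(C)C)C(=O)CC([O-])(N(C)OC)C(C)C | intermediate
8 | 7-methyl-3,3-bis(3-methylbut-2-enyl)octane-2,4,6-trione | CC(=O)C(CC=C(C)C)(CC=C(C)C)C(=O)CC(=O)C(C)C | intermediate
9 | dilithium dianion of 8 (β-diketonate plus acetyl methyl enolate) | [Li+].[Li+].C=C([O-])C(CC=C(C)C)(CC=C(C)C)C(=O)C=C([O-])C(C)C | intermediate
10 | 2,11-dimethyl-6,6-bis(3-methylbut-2-enyl)dodec-10-ene-3,5,7-trione | CC(C)C(=O)CC(=O)C(CC=C(C)C)(CC=C(C)C)C(=O)CCC=C(C)C | intermediate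
11 | carbon disulfide | S=C=S | starting material
12 | dipotassium ene-1,1-dithiolate of 10 (13 with two S–K in place of the two S–CH3 groups) | [K+].[K+].[S-]C([S-])=C(C(=O)C(C)C)C(=O)C(CC=C(C)C)(CC=C(C)C)C(=O)CCC=C(C)C | intermediate
13 | 4-[bis(methylsulfanyl)methylidene]-2,11-dimethyl-6,6-bis(3-methylbut-2-enyl)dodec-10-ene-3,5,7-trione | CSC(SC)=C(C(=O)C(C)C)C(=O)C(CC=C(C)C)(CC=C(C)C)C(=O)CCC=C(C)C | intermediate
14 | lithium enolate of 13 across ring positions C5 and C4 (chain C7=C8, geometry undefined) | [Li+].CSC(SC)=C(C(=O)C(C)C)C(=O)C(CC=C(C)C)(CC=C(C)C)C([O-])=CCC=C(C)C | intermediate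
15 | 5-hydroxy-3-(methylsulfanyl)-2-(2-methylpropanoyl)-4,6,6-tris(3-methylbut-2-enyl)cyclohexa-2,4-dien-1-one | CSC1=C(C(=O)C(C)C)C(=O)C(CC=C(C)C)(CC=C(C)C)C(O)=C1CC=C(C)C | intermediate
16 | colupulone, 3,5-dihydroxy-2-(2-methylpropanoyl)-4,6,6-tris(3-methylbut-2-enyl)cyclohexa-2,4-dien-1-one | CC(C)=CCC1=C(O)C(CC=C(C)C)(CC=C(C)C)C(=O)C(C(=O)C(C)C)=C1O | target

Total step count: 6. Longest linear sequence: 6 steps (1 → 16).

Steps most likely to fail

Step 5 (key step). The C4 enolate may close through oxygen instead of carbon or rest as an aldol adduct on the isobutyryl carbonyl. The liberated thiolate may also cleave the non-enolisable 1,3-diketone before closure is complete. The fallback gives up the open-chain closure; it sets out from prenyl bromide 2 and comes back at colupulone 16. Friedel–Crafts acylation of commercial benzene-1,3,5-triol with isobutyryl chloride and AlCl3 should give 2-methyl-1-(2,4,6-trihydroxyphenyl)propan-1-one F1. Its phenolate is then C-prenylated three times with 2 (NaOMe, MeOH, 0 °C). The third alkylation, at an already prenylated ring carbon, dearomatises the ring to 16. This base-mediated dearomatising prenylation of acylphloroglucinols is a known reaction type.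

Step 6. Hydroxide may displace methanethiolate from the delocalised enolate of 15 too slowly, may open the ring by retro-Claisen attack at C1 or C5, or the electron-rich enolate may autoxidise. The fallback brings C3 in with its oxygen already attached; it sets out from triketone 10 and comes back at 16, bypassing 13 and 15. Magnesium-mediated C-acylation of the β-diketone of 10 (MgCl2, pyridine, methyl chloroformate, CH2Cl2) should give methyl 9-methyl-2-(2-methylpropanoyl)-4,4-bis(3-methylbut-2-enyl)-3,5-dioxodec-8-enoate F2. LiN(SiMe3)2 (3 equiv, THF) then forms the C4 enolate, which closes the ring by Dieckmann condensation on the ester with loss of methoxide. Acidification gives 16. Both operations are known reaction types (C-acylation of magnesium β-diketonates; Claisen cyclisation of polyketo esters to cyclic β-triketones).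

Step 3. Proton exchange between dianion 9 and the mono-alkylated product may cause a second alkylation at the same carbon, or alkylation may spill over to the diketonate carbon. The fallback reverses the order of the two chain extensions; it sets out from diketone 4 and comes back at 10. The mono-enolate of 4 (LiN(i-Pr)2, 1 equiv, THF, −78 °C) is alkylated with 2 to give 8-methyl-3,3-bis(3-methylbut-2-enyl)non-7-ene-2,4-dione F3. Kinetic deprotonation of its remaining acetyl methyl group with the bulky lithium 2,2,6,6-tetramethylpiperidide at −78 °C, then acylation with amide 5, gives 10. Regiocontrol then rests on the kinetic preference for methyl over methylene deprotonation instead of on the anion hierarchy.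

Further compounds
F1 | step 5 | 2-methyl-1-(2,4,6-trihydroxyphenyl)propan-1-one | CC(C)C(=O)c1c(O)cc(O)cc1O
F2 | step 6 | methyl 9-methyl-2-(2-methylpropanoyl)-4,4-bis(3-methylbut-2-enyl)-3,5-dioxodec-8-enoate (racemic, enolisable) | COC(=O)C(C(=O)C(C)C)C(=O)C(CC=C(C)C)(CC=C(C)C)C(=O)CCC=C(C)C
F3 | step 3 | 8-methyl-3,3-bis(3-methylbut-2-enyl)non-7-ene-2,4-dione | CC(=O)C(CC=C(C)C)(CC=C(C)C)C(=O)CCC=C(C)C
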